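All constants were set for the occasion; what happens was integrated by code.

Before you spread solid reagent and substrate over a plate, decide how much substrate the partner can carry through both additions, starting from this flask.

substrate 0.060 M (fed, over 1.0 h); solid reagent 0.0600 M; time 40 h

    substrate + partner → intermediate A (k1 = 0.505 L mol⁻¹ min⁻¹)
    partner + intermediate A → intermediate B (k2 = 1.86 L mol⁻¹ min⁻¹)
    intermediate B → side product (k3 = 0.0308 min⁻¹)
    intermediate B → target (k4 = 0.0173 min⁻¹)
    solid reagent ⇌ partner, rate k5*(cs5 - [partner]) while solid is left; crystals form when [partner] > cs5 (cs5 = 40 mM, k5 = 1.78 min⁻¹)

* at 40 h, what has stopped the reaction, if anything has (for what has run out or reacted, a solid counts together with what of it has only dissolved) (all of the substrate has reacted / it is still moving / the partner has run out first)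
* conversion of substrate at 40 h
* amount of target at 40 h, in percent of the substrate charged
* amount of side product at 40 h, in percent of the substrate charged

- as a solid, counted per litre of solution: solid reagent
- at the start none of the solid reagent is in solution
- the reaction counts as stopped when no species that holds the substrate changes by six tenths of a point or more over the second half of the time
- run time (flask): 40 h

The solid reagent feeds the partner, and each substrate that reaches intermediate B has taken two partners. So the charge calls for 0.120 M and the flask holds 0.0600 M, less, which makes the partner the limiting reagent. The number you want is the fraction of the substrate charged that receives both additions, and there are two ways to it.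

The first way is a count: if each intermediate A found its second partner, the fraction would be

cBs / need = 50.0%.

The second way lets the additions compete. Both are first order in the partner, so its level drops out of their ratio, the selectivity factor k2/k1 = 3.68. I reckon as if the whole substrate stood there from the start, which is my simplification. Write κ for this factor, s for the substrate left and m for the intermediate A stranded, both as fractions of the charge; then m = (s − s^κ)/(κ − 1). With ρ = cBs/cA = 1.00, the partner balance gives a conversion of (ρ + m)/2. Two passes, starting from the count:

s = 50.0%, m = 15.7%

s = 42.1%, m = 14.2%

This gives a conversion of 57.1% and, as (ρ − m)/2, the through-share, the fraction of the substrate charged that the partner carries to intermediate B, of 42.9%.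

The two ways part by 7.1 percentage points, and the count is the one that cheats: the second addition is faster than the first by a factor of 3.68, yet the first keeps running, so partner goes into intermediate A that then waits.

Intermediate B has half-lives of 0.38 h and 0.67 h by its two steps, far shorter than 40 h, so I let it drain completely, with 36.0% going to target:

target 15.4%, side product 27.5%.

The forecast says the partner has run out first, with conversion 57%, target 15.6% and side product 27.7%, and “a little intermediate A stranded”, its yields standing slightly above mine.

This flask gives the partner has run out first, with conversion 56.7%, target 15.6% and side product 27.7%, which together make 43.3% against the through-share of 42.9%. The neighbouring flask, like this one but richer in solid reagent, holds 0.10 M of it, still less than 0.120 M. Its two passes run s = 16.7%, m = 6.16%, then s = 13.6%, m = 5.04%. Its through-share is therefore 80.8%, which means 29.1% target and 51.7% side product. The neighbouring flask gives 29.0% target and 51.7% side product at 40.0 h.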